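**Plan**

1. Retrosynthesis: global desilylation comes last. Ring C is then cut at C2–C3 and C4–C4a, leaving an α-acetoxy benzyl aryl ether (ring A–O1–C2(OAc)–ring B) and ethoxyacetylene as the C3–C4 unit. The acetal is cut to an aryl ester of a ring A phenol and a ring B benzoic acid.
2. Enabling feature: O1 links C8a of ring A to the benzylic C2 that carries the para-oxygenated ring B, so loss of acetate gives the cationic 2-oxadiene C4a=C8a–O1(+)=C2. C4a is ortho to O1, para to O7, and the only free ortho position because C8 bears the side chain.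
3. Forward: ring A (from resorcinol by ortho-lithiation/prenylation, Shi epoxidation, epoxide-to-allylic-alcohol isomerisation) and ring B (double linear Negishi prenylation) are made separately. A temporary seven-membered di-tert-butylsilylene ring ties the carbinol oxygen to O7 and leaves O1–H as the only phenol.
4. Esterification and reductive acetylation give the acetal; the acid-catalysed annulation with ethoxyacetylene then builds ring C in one operation, and fluoride removes the silylene and the silyl ether.
5. Stereochemistry: the (R)-carbinol comes from the Shi epoxidation (reagent control, retained on isomerisation). (2S) is set in the annulation by a chiral counter-anion acting on a planar oxocarbenium ion, so both acetal epimers converge.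

Key step: step 12

Remark: flavanone numbering is used (O1, C2, C3, C4, C4a, C5–C8, C8a; ring B primed). The SMILES is read as (2S) at C2 and (R) at the side-chain carbinol. The sense of induction of the chiral acid in step 12 cannot be predicted with certainty, so the catalyst antipode that delivers 2S is taken.

**Route**

Step 1
Reactants: 1 resorcinol
Product: 2 1,3-bis(methoxymethoxy)benzene
Conditions: MOMCl, iPr2NEt, CH2Cl2, 0 °C to rt
Reagents that add atoms: chloromethyl methyl ether, COCCl
Why: Williamson-type O-alkylation of both phenols gives the bis-acetal whose two oxygens will direct lithiation to the carbon between them.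

Step 2
Reactants: 2 1,3-bis(methoxymethoxy)benzene
Product: 3 1,3-bis(methoxymethoxy)-2-(3-methylbut-2-en-1-yl)benzene
Conditions: n-BuLi, THF, 0 °C to rt; prenyl bromide, −78 °C to rt
Reagents that add atoms: prenyl bromide (1-bromo-3-methylbut-2-ene), CC(C)=CCBr
Why: Directed ortho-metalation should occur at the position flanked by both MOM ethers, and the aryllithium should alkylate prenyl bromide at its primary carbon to give the linear prenyl arene.

Step 3
Reactants: 3 1,3-bis(methoxymethoxy)-2-(3-methylbut-2-en-1-yl)benzene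
Product: 4 (3R)-3-[2,6-bis(methoxymethoxy)benzyl]-2,2-dimethyloxirane
Conditions: D-fructose-derived Shi ketone (30 mol%), Oxone (KHSO5), K2CO3, Bu4NHSO4, aq. Na2B4O7 buffer, MeCN–dimethoxymethane, 0 °C
Reagents that add atoms: potassium peroxymonosulfate (KHSO5, active component of Oxone), [K+].[O-]S(=O)(=O)OO
Why: Shi asymmetric epoxidation of the trisubstituted olefin by the chiral dioxirane through the spiro transition state should set the (R) centre, as for other trisubstituted and trans olefins with the D-fructose-derived ketone.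

Step 4
Reactants: 4 (3R)-3-[2,6-bis(methoxymethoxy)benzyl]-2,2-dimethyloxirane
Product: 5 (2R)-1-[2,6-bis(methoxymethoxy)phenyl]-3-methylbut-3-en-2-ol
Conditions: Al(OiPr)3 (2 equiv), toluene, 110 °C
Reagents that add atoms: none
Why: Aluminium alkoxide-promoted epoxide-to-allylic-alcohol isomerisation opens the C–O bond at the tertiary carbon with loss of a methyl proton, so the C–O bond at the stereocentre is untouched and (R) is retained.

Step 5
Reactants: 5 (2R)-1-[2,6-bis(methoxymethoxy)phenyl]-3-methylbut-3-en-2-ol
Product: 7 2-[(2R)-2-hydroxy-3-methylbut-3-en-1-yl]benzene-1,3-diol, via tris(trimethylsilyl) ether 6 (not isolated)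
Conditions: Me3SiOTf (5 equiv), 2,2'-bipyridyl (7 equiv), CH2Cl2, 0 °C to rt; then H2O, rt
Reagents that add atoms: none
Why: Silyl triflate/2,2'-bipyridyl cleavage of aromatic MOM ethers proceeds through aryl silyl ethers under buffered, non-protic conditions, which should spare the isopropenyl carbinol that protic acid would cyclise onto the neighbouring phenol.

Step 6
Reactants: 7 2-[(2R)-2-hydroxy-3-methylbut-3-en-1-yl]benzene-1,3-diol
Product: 8 (4R)-2,2-di-tert-butyl-4-(prop-1-en-2-yl)-4,5-dihydro-1,3,2-benzodioxasilepin-6-ol (silylene bridging the carbinol oxygen and one phenol oxygen; the other phenol free)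
Conditions: tBu2Si(OTf)2 (1.05 equiv), 2,6-lutidine, CH2Cl2 (high dilution), −78 to 0 °C
Reagents that add atoms: di-tert-butylsilyl bis(trifluoromethanesulfonate), CC(C)(C)[Si](OS(=O)(=O)C(F)(F)F)(OS(=O)(=O)C(F)(F)F)C(C)(C)C
Why: Cyclic silylene formation between the carbinol and either of the two equivalent phenols (interchanged by rotation about the aryl–CH2 bond) should give one seven-membered ring and leave exactly one phenol free, without statistical mono-protection.

Step 7
Reactants: 9 methyl 3,5-dibromo-4-hydroxybenzoate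
Product: 10 methyl 3,5-dibromo-4-[(tert-butyldimethylsilyl)oxy]benzoate
Conditions: TBSCl, imidazole, DMF, rt
Reagents that add atoms: tert-butyldimethylsilyl chloride, CC(C)(C)[Si](C)(C)Cl
Why: Imidazole-promoted silylation of the acidic phenol masks it for the organozinc coupling and provides the silyl ether carried to the end.

Step 8
Reactants: 10 methyl 3,5-dibromo-4-[(tert-butyldimethylsilyl)oxy]benzoate
Product: 11 methyl 4-[(tert-butyldimethylsilyl)oxy]-3,5-bis(3-methylbut-2-en-1-yl)benzoate
Conditions: prenylZnBr (Me2C=CHCH2ZnBr, 3 equiv, THF solution), Pd(OAc)2 (2 mol%), CPhos (4 mol%), THF, rt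
Reagents that add atoms: prenylzinc bromide, CC(C)=CC[Zn]Br
Why: Double Negishi coupling in which the bulky biaryl phosphine on zerovalent palladium favours reductive elimination at the primary carbon of the prenyl group should give the linear diprenyl arene, the ester being inert to the organozinc.

Step 9
Reactants: 11 methyl 4-[(tert-butyldimethylsilyl)oxy]-3,5-bis(3-methylbut-2-en-1-yl)benzoate
Product: 13 4-[(tert-butyldimethylsilyl)oxy]-3,5-bis(3-methylbut-2-en-1-yl)benzoic acid, via trimethylstannyl ester 12 (not isolated)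
Conditions: Me3SnOH (4 equiv), 1,2-dichloroethane, 70 °C; then cold dilute aq. HCl wash
Reagents that add atoms: trimethyltin hydroxide (Me3SnOH), C[Sn](C)(C)O
Why: Neutral tin hydroxide ester hydrolysis should cleave the unhindered methyl ester while sparing the aryl silyl ether, which is shielded by the two ortho prenyl groups.

Step 10
Reactants: 8 silylene-bridged phenol; 13 4-[(tert-butyldimethylsilyl)oxy]-3,5-bis(3-methylbut-2-en-1-yl)benzoic acid
Product: 14 (4R)-2,2-di-tert-butyl-4-(prop-1-en-2-yl)-4,5-dihydro-1,3,2-benzodioxasilepin-6-yl 4-[(tert-butyldimethylsilyl)oxy]-3,5-bis(3-methylbut-2-en-1-yl)benzoate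
Conditions: N,N'-dicyclohexylcarbodiimide, DMAP (cat.), CH2Cl2, 0 °C to rt
Reagents that add atoms: none
Why: Steglich esterification joins the only free phenol to the acid and so forms the O1–C2 bond of the target at the ester oxidation level.

Step 11
Reactants: 14 aryl ester
Product: 16 acetoxy{4-[(tert-butyldimethylsilyl)oxy]-3,5-bis(3-methylbut-2-en-1-yl)phenyl}methyl ether of phenol 8 (both epimers at the acetal carbon), via aluminium hemiacetal 15 (not isolated)
Conditions: i-Bu2AlH (1.5 equiv), CH2Cl2, −78 °C; then pyridine, DMAP, Ac2O, −78 to −20 °C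
Reagents that add atoms: acetic anhydride, CC(=O)OC(C)=O
Why: Reductive acetylation, in which the ester is reduced only to the aluminium hemiacetal at −78 °C and this is O-acetylated in the flask, should give the α-acetoxy ether; the configuration of the new acetal carbon is irrelevant because it is erased in step 12.

Step 12
Reactants: 16 α-acetoxy ether (both acetal epimers)
Product: 18 (2S)-2-{4-[(tert-butyldimethylsilyl)oxy]-3,5-bis(3-methylbut-2-en-1-yl)phenyl}chroman-4-one with O7 and the (R)-carbinol oxygen bridged by the di-tert-butylsilylene, via 4-ethoxy-2H-chromene 17 (not isolated)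
Conditions: ethoxyacetylene (3 equiv, solution in hexanes), chiral imidodiphosphorimidate (IDPi) Brønsted acid (5 mol%, antipode giving 2S), CH2Cl2–toluene, −78 to −40 °C; then 5% aq. oxalic acid, THF, 0 °C
Reagents that add atoms: ethoxyacetylene, C#COCC; water, O
Why: Proposed new method: the chiral acid ionises either acetal epimer of 16 with loss of acetic acid (an acyloxy oxygen cannot stabilise a cation, so only the O-aryl oxocarbenium ion, the cationic 2-oxadiene C4a=C8a–O1(+)=C2 stabilised by the 4-silyloxyphenyl ring B, is formed), the CH terminus of ethoxyacetylene adds to C2, the resulting ethoxyketenium ion is captured by C4a of ring A, proton loss returns the acid, and the aqueous acid work-up hydrolyses enol ether 17 to the ketone. The closest known reaction types are the Lewis acid-mediated oxa-Povarov [4+2] annulation of aryl oxocarbenium ions with alkenes and the enantioselective addition of π-nucleophiles to oxocarbenium ions paired with confined imidodiphosphorimidate anions; new is their combination with an ynol ether as a ketene equivalent. Ring C closes as a six-membered ring by intramolecular Friedel–Crafts attack of the arene on the sp carbon of the ketenium ion (6-exo-dig with respect to the C=O(+) bond, the C3=C4 bond lying inside the new ring), so the whole is a stepwise formal [4+2]. C2 is set in the first C–C bond formation by the chiral counter-anion (catalyst control on a planar cation, hence stereoconvergent for both acetal epimers), and the remote (R)-carbinol centre is not touched. The step needs chemoselectivity for the ynol ether over the prenyl and isopropenyl alkenes and over intermolecular arylation, which its higher nucleophilicity and its excess (part of which also takes up the acetic acid) should secure, and regioselective closure, which is secured because C4a is the only free position ortho to O1 and is para to the O7 silyloxy group.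

Step 13
Reactants: 18 silyl-protected (2S)-flavanone
Product: 19 (2S)-7-hydroxy-8-[(2R)-2-hydroxy-3-methylbut-3-en-1-yl]-2-[4-hydroxy-3,5-bis(3-methylbut-2-en-1-yl)phenyl]chroman-4-one (CNP0127055.2)
Conditions: HF·pyridine, pyridine, THF, 0 °C to rt
Reagents that add atoms: none
Why: Fluoride cleaves the Si–O bonds of the silylene and of the aryl silyl ether, and the pyridine-buffered, slightly acidic medium should avoid the base-mediated ring opening to the chalcone that would epimerise C2.

**Compound list**

1 | resorcinol (benzene-1,3-diol) | Oc1cccc(O)c1 | starting material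
2 | 1,3-bis(methoxymethoxy)benzene | COCOc1cccc(OCOC)c1 | intermediate
3 | 1,3-bis(methoxymethoxy)-2-(3-methylbut-2-en-1-yl)benzene | CC(C)=CCc1c(OCOC)cccc1OCOC | intermediate
4 | (3R)-3-[2,6-bis(methoxymethoxy)benzyl]-2,2-dimethyloxirane | CC1(C)O[C@@H]1Cc1c(OCOC)cccc1OCOC | intermediate
5 | (2R)-1-[2,6-bis(methoxymethoxy)phenyl]-3-methylbut-3-en-2-ol | C=C(C)[C@H](O)Cc1c(OCOC)cccc1OCOC | intermediate
6 | tris(trimethylsilyl) ether of triol 7 (two aryl and one carbinol silyl ether, R) | C=C(C)[C@H](O[Si](C)(C)C)Cc1c(O[Si](C)(C)C)cccc1O[Si](C)(C)C | intermediate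
7 | 2-[(2R)-2-hydroxy-3-methylbut-3-en-1-yl]benzene-1,3-diol | C=C(C)[C@H](O)Cc1c(O)cccc1O | intermediate
8 | (4R)-2,2-di-tert-butyl-4-(prop-1-en-2-yl)-4,5-dihydro-1,3,2-benzodioxasilepin-6-ol | C=C(C)[C@H]1Cc2c(O)cccc2O[Si](C(C)(C)C)(C(C)(C)C)O1 | intermediate
9 | methyl 3,5-dibromo-4-hydroxybenzoate | COC(=O)c1cc(Br)c(O)c(Br)c1 | starting material
10 | methyl 3,5-dibromo-4-[(tert-butyldimethylsilyl)oxy]benzoate | COC(=O)c1cc(Br)c(O[Si](C)(C)C(C)(C)C)c(Br)c1 | intermediate
11 | methyl 4-[(tert-butyldimethylsilyl)oxy]-3,5-bis(3-methylbut-2-en-1-yl)benzoate | COC(=O)c1cc(CC=C(C)C)c(O[Si](C)(C)C(C)(C)C)c(CC=C(C)C)c1 | intermediate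
12 | trimethylstannyl 4-[(tert-butyldimethylsilyl)oxy]-3,5-bis(3-methylbut-2-en-1-yl)benzoate | C[Sn](C)(C)OC(=O)c1cc(CC=C(C)C)c(O[Si](C)(C)C(C)(C)C)c(CC=C(C)C)c1 | intermediate
13 | 4-[(tert-butyldimethylsilyl)oxy]-3,5-bis(3-methylbut-2-en-1-yl)benzoic acid | OC(=O)c1cc(CC=C(C)C)c(O[Si](C)(C)C(C)(C)C)c(CC=C(C)C)c1 | intermediate
14 | aryl ester of phenol 8 with acid 13 | C=C(C)[C@H]1Cc2c(OC(=O)c3cc(CC=C(C)C)c(O[Si](C)(C)C(C)(C)C)c(CC=C(C)C)c3)cccc2O[Si](C(C)(C)C)(C(C)(C)C)O1 | intermediate
15 | diisobutylaluminium hemiacetal of ester 14 | C=C(C)[C@H]1Cc2c(OC(O[Al](CC(C)C)CC(C)C)c3cc(CC=C(C)C)c(O[Si](C)(C)C(C)(C)C)c(CC=C(C)C)c3)cccc2O[Si](C(C)(C)C)(C(C)(C)C)O1 | intermediate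
16 | α-acetoxy benzyl aryl ether (both epimers at the acetal carbon) | C=C(C)[C@H]1Cc2c(OC(OC(C)=O)c3cc(CC=C(C)C)c(O[Si](C)(C)C(C)(C)C)c(CC=C(C)C)c3)cccc2O[Si](C(C)(C)C)(C(C)(C)C)O1 | intermediate
17 | (2S)-4-ethoxy-2H-chromene (ring C enol ether of 18) | C=C(C)[C@H]1Cc2c3O[C@H](c4cc(CC=C(C)C)c(O[Si](C)(C)C(C)(C)C)c(CC=C(C)C)c4)C=C(OCC)c3ccc2O[Si](C(C)(C)C)(C(C)(C)C)O1 | intermediate
18 | silyl-protected (2S)-flavanone (O4' as TBS ether; O7 and the (R)-carbinol oxygen bridged by di-tert-butylsilylene) | C=C(C)[C@H]1Cc2c3O[C@H](c4cc(CC=C(C)C)c(O[Si](C)(C)C(C)(C)C)c(CC=C(C)C)c4)CC(=O)c3ccc2O[Si](C(C)(C)C)(C(C)(C)C)O1 | intermediate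
19 | (2S)-7-hydroxy-8-[(2R)-2-hydroxy-3-methylbut-3-en-1-yl]-2-[4-hydroxy-3,5-bis(3-methylbut-2-en-1-yl)phenyl]chroman-4-one | C=C(C)[C@H](O)Cc1c(O)ccc2c1O[C@H](c1cc(CC=C(C)C)c(O)c(CC=C(C)C)c1)CC2=O | target

**Step count and risks**

Total step count: 13. Longest linear sequence: 10 steps (steps 1–6 and 10–13).

Steps most likely to fail:

1. Step 12 (proposed new method). Possible failures are poor enantiofacial discrimination in the ion pair, consumption of the ynol ether and the acid by direct protonation, or capture of the ketenium ion by acetate before ring closure. Fallback with known chemistry, from 16 back to 18: a Me3SiOTf-catalysed Mukaiyama-type addition of 1-(tert-butyldimethylsilyloxy)-1-methoxyethene to 16, run with a chiral squaramide hydrogen-bond donor (a known way to add silyl ketene acetals enantioselectively to aryl-stabilised oxocarbenium ions), should give the methyl (3S)-3-aryloxy-3-arylpropanoate F1. Me3SnOH hydrolysis should give the acid F2, and 1-chloro-N,N,2-trimethylprop-1-en-1-amine should give the acid chloride F3. SnCl4 (CH2Cl2, −78 °C) should then close ring C by Friedel–Crafts acylation at C4a to give 18. If the addition is unselective, the C2 epimers of 18 are diastereomers and would be separated by chromatography.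

2. Step 11. The aluminium hemiacetal of an aryl ester may collapse with loss of the aryloxide before acetylation, leading to over-reduction. Fallback, from 11 (and 8) back to 16: i-Bu2AlH reduction of 11 should give the benzyl alcohol F4 and MnO2 oxidation the aldehyde F5. Addition of acetyl bromide (CH2Cl2, 0 °C, no Lewis acid) should give the α-bromobenzyl acetate F6, and O-alkylation of phenol 8 with it (iPr2NEt, CH2Cl2, −20 °C) should give 16.

3. Step 5. The liberated phenol may cyclise onto the isopropenyl carbinol, or the allylic alcohol may ionise, during acetal cleavage. Fallback, from 3 back to 7: the MOM groups are removed at the robust prenyl stage (HCl, MeOH) to give 2-prenylresorcinol F7. Silylation (TBSCl, imidazole) should give the bis-silyl ether F8, Shi epoxidation the (R)-epoxide F9, and Al(OiPr)3 isomerisation the allylic alcohol F10. K2CO3 in MeOH should then cleave the two aryl silyl ethers under basic conditions to give 7.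

**Further compounds**

F1 | step 12 | methyl (3S)-3-{4-[(tert-butyldimethylsilyl)oxy]-3,5-bis(3-methylbut-2-en-1-yl)phenyl}-3-(aryloxy)propanoate (aryloxy = phenol 8) | C=C(C)[C@H]1Cc2c(O[C@@H](CC(=O)OC)c3cc(CC=C(C)C)c(O[Si](C)(C)C(C)(C)C)c(CC=C(C)C)c3)cccc2O[Si](C(C)(C)C)(C(C)(C)C)O1
F2 | step 12 | (3S)-3-aryl-3-(aryloxy)propanoic acid from F1 | C=C(C)[C@H]1Cc2c(O[C@@H](CC(=O)O)c3cc(CC=C(C)C)c(O[Si](C)(C)C(C)(C)C)c(CC=C(C)C)c3)cccc2O[Si](C(C)(C)C)(C(C)(C)C)O1
F3 | step 12 | (3S)-3-aryl-3-(aryloxy)propanoyl chloride from F2 | C=C(C)[C@H]1Cc2c(O[C@@H](CC(=O)Cl)c3cc(CC=C(C)C)c(O[Si](C)(C)C(C)(C)C)c(CC=C(C)C)c3)cccc2O[Si](C(C)(C)C)(C(C)(C)C)O1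
F4 | step 11 | {4-[(tert-butyldimethylsilyl)oxy]-3,5-bis(3-methylbut-2-en-1-yl)phenyl}methanol | OCc1cc(CC=C(C)C)c(O[Si](C)(C)C(C)(C)C)c(CC=C(C)C)c1
F5 | step 11 | 4-[(tert-butyldimethylsilyl)oxy]-3,5-bis(3-methylbut-2-en-1-yl)benzaldehyde | O=Cc1cc(CC=C(C)C)c(O[Si](C)(C)C(C)(C)C)c(CC=C(C)C)c1
F6 | step 11 | bromo{4-[(tert-butyldimethylsilyl)oxy]-3,5-bis(3-methylbut-2-en-1-yl)phenyl}methyl acetate | CC(=O)OC(Br)c1cc(CC=C(C)C)c(O[Si](C)(C)C(C)(C)C)c(CC=C(C)C)c1
F7 | step 5 | 2-(3-methylbut-2-en-1-yl)benzene-1,3-diol | CC(C)=CCc1c(O)cccc1O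
F8 | step 5 | 1,3-bis[(tert-butyldimethylsilyl)oxy]-2-(3-methylbut-2-en-1-yl)benzene | CC(C)=CCc1c(O[Si](C)(C)C(C)(C)C)cccc1O[Si](C)(C)C(C)(C)C
F9 | step 5 | (3R)-3-{2,6-bis[(tert-butyldimethylsilyl)oxy]benzyl}-2,2-dimethyloxirane | CC1(C)O[C@@H]1Cc1c(O[Si](C)(C)C(C)(C)C)cccc1O[Si](C)(C)C(C)(C)C
F10 | step 5 | (2R)-1-{2,6-bis[(tert-butyldimethylsilyl)oxy]phenyl}-3-methylbut-3-en-2-ol | C=C(C)[C@H](O)Cc1c(O[Si](C)(C)C(C)(C)C)cccc1O[Si](C)(C)C(C)(C)C
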